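The earlier runs and the new flask come from a simulation on assumed constants, and the scatter is random.

Early in a run the open question is when chains start, so the decision for the next batch is this: can zeta stay as written, or does it need less radical scavenger to show anything in its time?

| flask | free monomer | initiator | radical scavenger | temperature | remark | time |
|---|---|---|---|---|---|---|
| winter | 0.52 M | 3.5 mol% | 1.1 mol% | −19 °C | run made earlier |  |
| midnight | 0.52 M | 5.5 mol% | 1.1 mol% | 6 °C | run made earlier |  |
| spring | 1 M | 2.5 mol% | 1.1 mol% | −19 °C | run made earlier |  |
| zeta | 0.52 M | 2.5 mol% | 1.1 mol% | −30 °C |  | 25 h |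
| beta | 0.52 M | 2.5 mol% | 1.1 mol% | −15 °C |  | 25 h |
| epsilon | 0.52 M | 2.5 mol% | 1.1 mol% | 15 °C |  | 25 h |
| delta | 0.52 M | 2.5 mol% | 1.1 mol% | 0 °C |  | 25 h |

- winter (time / h: monomer in chains / %, isomer of the product / %): 0.833: 0, 0; 3.00: 1.2, 0; 5.00: 0.5, 0; 8.00: 1.2, 0; 12.0: 1.5, 1.7; 15.0: 0, 0.9
- midnight (time / h: monomer in chains / %, isomer of the product / %): 0.667: 22.0, 6.1; 1.33: 30.3, 27.1; 2.00: 26.7, 47.6; 2.50: 21.7, 56.9; 3.00: 19.4, 68.0; 4.00: 13.5, 82.0
- spring (time / h: monomer in chains / %, isomer of the product / %): 1.33: 0, 0; 4.00: 0, 1.8; 8.00: 0, 0.6; 12.0: 0, 1.4; 15.0: 1.2, 0

(each reading ± 1 percentage point)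

1. the flask with the highest share of monomer in chains in all that became monomer in chains or isomer of the product ("all alike" if they lie within 1.5 percentage points) (zeta / beta / epsilon / delta / all alike)
2. share of monomer in chains in all that became monomer in chains or isomer of the product, zeta
3. share of monomer in chains in all that became monomer in chains or isomer of the product, beta
4. share of monomer in chains in all that became monomer in chains or isomer of the product, epsilon
5. share of monomer in chains in all that became monomer in chains or isomer of the product, delta

- the numbers in the tables scatter by 1 percentage point (one standard deviation)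
- candidate steps: initiator -> 2 initiating radical; free monomer + initiating radical -> growing radical + monomer in chains; free monomer + growing radical -> monomer in chains + growing radical; 2 growing radical -> dead chain; growing radical + radical scavenger -> ended chains; monomer in chains <-> isomer of the product

Suppose each initiator lost gives two initiating radicals, each of these becomes a growing radical, and each growing radical is ended by one radical scavenger. The delay (induction period) then closes at a fixed fraction of initiator left. This hold mark, one minus the scavenger charge over twice the initiator charge, is 78.0% for zeta, beta, epsilon and delta, which share these charges.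

You can get the clock from the midnight run by working with the fraction of free monomer left, that is, one minus chains and isomer. Its logarithm falls at 0.772 h⁻¹ between the first and third readings. Run back, that line starts at 0.240 h. The midnight mark is 90.0%, so the initiator in the midnight run is lost at about 0.440 h⁻¹ at 6 °C, as a reading.

The winter run stays near the scatter through 15.0 h. Its mark is 84.3%, so its initiator is lost at no more than about 0.0114 h⁻¹ at −19 °C.

At that ceiling, zeta's mark takes 21.8 h to reach, which is shorter than its 25 h. But zeta is colder than winter, and the loss need slow by a factor of only 1.15, while from midnight to winter it slowed by at least 38.6. So I commit to zeta's hold lasting the whole run, which means that zeta as charged shows no chains above the scatter, even though I also expect it to have the highest share. If zeta is to give a reading in its time, the next batch should carry less radical scavenger. Beta, warmer than winter, gets no such floor and may cross the mark.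

The forecast names zeta, with 92% for zeta, 70% for beta, 3% for epsilon and 5% for delta, and adds “These low-temperature shares are very uncertain”.

The simulation gives zeta as the highest, with 94.4% in zeta, 84.6% in beta, 9.25% in epsilon and 4.97% in delta.

    initiator → 2 initiating radical (k = 0.00235 min⁻¹, Ea = 96.0 kJ mol⁻¹)
    free monomer + initiating radical → growing radical + monomer in chains (k = 3.25 × 10⁵ L mol⁻¹ min⁻¹, Ea = 30.0 kJ mol⁻¹)
    free monomer + growing radical → monomer in chains + growing radical, rate k3*[growing radical]*[free monomer] (k = 17100 L mol⁻¹ min⁻¹, Ea = 37.0 kJ mol⁻¹)
    2 growing radical → dead chain (k = 7.00 × 10⁶ L mol⁻¹ s⁻¹, Ea = 9.00 kJ mol⁻¹)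
    growing radical + radical scavenger → ended chains (k = 2.56 × 10⁵ L mol⁻¹ s⁻¹, Ea = 16.0 kJ mol⁻¹)
    monomer in chains ⇌ isomer of the product (K = 22.4, k = 0.00822 min⁻¹, Ea = 86.0 kJ mol⁻¹, ΔH = −36.0 kJ mol⁻¹)
    (constants at 0 °C)

In zeta the relaxation half-life between monomer in chains and isomer of the product is 149 h, long against the 25 h of the run. Zeta still has 98.1% of its initiator, above the mark of 78.0%, and 91.4% of its radical scavenger, and its monomer in chains stands at 0.0926% against a scatter of 1 percentage point. Beta has 73.9% of its initiator left at 25.0 h, below the same mark, and its radical scavenger stands at 0%.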